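## Retrosynthetic overview
1. The target comes from the tetracyclic C11 ketone **18**. The late steps are allylic oxidation at C6, a C12 methylene unit, hydrogenation (sets C7 and C12), hydride reduction (sets C11), O‑methylation and O‑acetylation.
2. The ten‑membered carbocycle and the 2,9‑ether come from keto‑enal **16**. The C10 enol closes onto C9, and C2‑OH then captures the C9 allyl cation across the ring.
3. The oxepane forms when C16‑OH adds to C3 of the Δ3 alkene, which acts as a C3 cation equivalent.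
4. The cyclohexane forms when the C14=C15 π‑bond attacks electrophilic C1 with loss of H‑16. This is the terpene‑cyclase type of closure and gives the isopropenyl group.
5. The acyclic C19 chain comes from sulcatone, ethyl formate (C1) and geranyl acetate. Ring order: cyclohexane, then oxepane, then the ten‑membered ring and the tetrahydrofuran in one operation.

Assumption: atom labels C1–C20 follow the eunicellane/asbestinane skeleton of the target (ethers C2–O–C9 and C3–O–C16, OMe at C6, OAc at C11, methyls on C3, C7, C12, C15).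

## Route

Step 1
Reactants: 1 6-methylhept-5-en-2-one (sulcatone); 2 ethyl formate
Product: 4 (1Z)-1-hydroxy-7-methylocta-1,6-dien-3-one, via lithium enolate 3 (not isolated)
Conditions: LDA, THF, −78 °C; then 2, −78 to 0 °C; aq. HCl
Reagents that add atoms: ethyl formate, CCOC=O
Why: Claisen formylation of the kinetic methyl-side enolate joins C10 to C1, and no stereocentre is formed.

Step 2
Reactants: 4 (1Z)-1-hydroxy-7-methylocta-1,6-dien-3-one
Product: 5 (1E)-7-methyl-3-oxoocta-1,6-dien-1-yl trifluoromethanesulfonate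
Conditions: Tf2O, i-Pr2NEt, CH2Cl2, −78 °C
Reagents that add atoms: triflic anhydride, O=S(=O)(OS(=O)(=O)C(F)(F)F)C(F)(F)F
Why: O-sulfonylation of the formyl-ketone enolate gives the dipole-minimised (E)-β-triflyloxy enone, a β-acyl vinyl electrophile.

Step 3
Reactants: 6 geranyl acetate
Product: 7 (2E,6E)-3,7-dimethyl-8-oxooct-2,6-dien-1-yl acetate
Conditions: SeO2, 1,4-dioxane, 80 °C
Reagents that add atoms: selenium dioxide, O=[Se]=O
Why: Riley allylic oxidation (ene, then [2,3]-shift) attacks only the (E)-methyl group of the electron-rich terminal alkene and gives the C2 aldehyde.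

Step 4
Reactants: 5 (1E)-7-methyl-3-oxoocta-1,6-dien-1-yl trifluoromethanesulfonate; 7 (2E,6E)-3,7-dimethyl-8-oxooct-2,6-dien-1-yl acetate
Product: 8 (2E,6E,8S,9E)-8-hydroxy-3,7,15-trimethyl-11-oxohexadeca-2,6,9,14-tetraen-1-yl acetate
Conditions: CrCl2, NiCl2 (cat.), chiral oxazoline–sulfonamide ligand, Et3N, THF, rt
Reagents that add atoms: none
Why: Asymmetric Nozaki–Hiyama–Kishi coupling forms C1–C2, tolerates enone and acetate, and sets (2S) by ligand-controlled attack on the Si face of the aldehyde.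

Step 5
Reactants: 8 (2E,6E,8S,9E)-8-hydroxy-3,7,15-trimethyl-11-oxohexadeca-2,6,9,14-tetraen-1-yl acetate
Product: 10 (2E,6E,8S)-8-hydroxy-3,7-dimethyl-8-[(1R,2R)-5-oxo-2-(prop-1-en-2-yl)cyclohexyl]octa-2,6-dien-1-yl acetate, via aluminium enolate 9 (not isolated)
Conditions: Me2AlCl (3 equiv), CH2Cl2, −78 to −30 °C; aq. Rochelle salt
Reagents that add atoms: none
Why: In this Lewis-acid-promoted intramolecular conjugate ene (cation–olefin) cyclisation, C14=C15 attacks C1 through a chair with both new substituents equatorial (C1/C14 trans) and anti to the C2–O bond (Felkin-type), while Me2AlCl removes H-16 as methane so that the isopropenyl group forms instead of hydride shifts.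

Step 6
Reactants: 10 (2E,6E,8S)-8-hydroxy-3,7-dimethyl-8-[(1R,2R)-5-oxo-2-(prop-1-en-2-yl)cyclohexyl]octa-2,6-dien-1-yl acetate
Product: 12 (2E,6E,8S)-8-hydroxy-8-{(1R,2S)-2-[(2R)-1-hydroxypropan-2-yl]-5-oxocyclohexyl}-3,7-dimethylocta-2,6-dien-1-yl acetate, via B-alkyl-9-BBN borinate 11 (not isolated)
Conditions: 9-BBN (2.5 equiv), THF, 0 °C to rt; 30% H2O2, pH 7 buffer
Reagents that add atoms: hydrogen peroxide, OO
Why: Brown hydroboration–oxidation with 9-BBN takes only the 1,1-disubstituted alkene, and attack anti to C1 in the conformer with H-14 eclipsing C15=C16 gives (15R).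

Step 7
Reactants: 12 (2E,6E,8S)-8-hydroxy-8-{(1R,2S)-2-[(2R)-1-hydroxypropan-2-yl]-5-oxocyclohexyl}-3,7-dimethylocta-2,6-dien-1-yl acetate
Product: 14 oxepane-fused cyclohexanone acetate (1R,2S,3S,14S,15R;7E) with C3–O–C16 ether and free 2-OH and C9-OAc, via C4-organomercurial 13 (not isolated)
Conditions: Hg(O2CCF3)2, CH2Cl2, −20 °C; then n-Bu3SnH, rt
Reagents that add atoms: none
Why: In this intramolecular oxymercuration–demercuration (7-exo, Markovnikov) only Δ3 has a hydroxyl within reach, and delivery of O-16 from the C1 side of the conformer with H-2 eclipsing the C3 methyl gives (3S), syn to O-2.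

Step 8
Reactants: 14 oxepane-fused cyclohexanone acetate
Product: 15 oxepane-fused cyclohexanone allylic alcohol (1R,2S,3S,14S,15R;7E) with C9-OH
Conditions: K2CO3 (cat.), MeOH, 0 °C
Reagents that add atoms: none
Why: Zemplén-type transesterification removes the only protecting group without touching ketone or ethers.

Step 9
Reactants: 15 oxepane-fused cyclohexanone allylic alcohol
Product: 16 oxepane-fused keto-enal (1R,2S,3S,14S,15R;7E) with C9 aldehyde
Conditions: MnO2, CH2Cl2, rt
Reagents that add atoms: none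
Why: MnO2 oxidises only the allylic primary alcohol, because the secondary 2-OH is no longer allylic.

Step 10
Reactants: 16 oxepane-fused keto-enal
Product: 18 tetracyclic ketone (1S,2S,3S,9S,10R,14S,15R;7E) with 2,9- and 3,16-ether bridges and C11=O, via ten-membered aldol 17 (not isolated)
Conditions: Sc(OTf)3 (10 mol %), 4 Å MS, (CH2Cl)2, 0.5 mM, 40 °C
Reagents that add atoms: none
Why: Proposed new method: the acid makes enolisation and aldol addition to the activated enal reversible, and only the C10 adduct 17 places its allylic C9-OH 1,4 to C2-OH, so ionisation to the C7–C9 allyl cation and 5-exo capture by O-2 drains the equilibrium irreversibly; C10 settles as the cis-fused epimer and C9 with C8 cis to C3, the only way the bridge can span the ring; closest known types are acid-catalysed intramolecular aldol reaction and dehydrative SN1 allylic etherification.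

Step 11
Reactants: 18 tetracyclic ketone
Product: 19 (6R)-6-hydroxy tetracyclic ketone (7E)
Conditions: SeO2 (0.5 equiv), t-BuOOH, CH2Cl2, rt
Reagents that add atoms: tert-butyl hydroperoxide, CC(C)(C)OO
Why: Sharpless-modified Riley oxidation of the only alkene hits the CH2 at the (E)-position of the more substituted terminus (C6), and the suprafacial ene/[2,3] sequence on the exposed outer face of the E-oxonene places the oxygen as 6R.

Step 12
Reactants: 19 (6R)-6-hydroxy tetracyclic ketone
Product: 20 12-methylene-6-hydroxy tetracyclic ketone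
Conditions: (CH2O)n, i-Pr2NH·CF3CO2H, THF, reflux
Reagents that add atoms: formaldehyde, C=O
Why: In this Mannich-type α-methylenation only C12 carries the two α-hydrogens needed for amine elimination, so C20 enters regioselectively and stays sp2.

Step 13
Reactants: 20 12-methylene-6-hydroxy tetracyclic ketone
Product: 21 (6R,7R,12R)-6-hydroxy-7,12-dimethyl saturated tetracyclic ketone
Conditions: H2 (4 atm), [Ir(cod)(py)(PCy3)]PF6 (10 mol %), CH2Cl2, rt
Reagents that add atoms: none
Why: In this Crabtree hydrogenation the 6-OH directs H2 to Δ7 in the A(1,2)-minimised conformer (O-6 and the C7 methyl end up syn, 7R), and the exocyclic enone is reduced from the convex face opposite axial C9, which pushes the C12 methyl to the concave face (12R).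

Step 14
Reactants: 21 (6R,7R,12R)-6-hydroxy-7,12-dimethyl saturated tetracyclic ketone
Product: 22 6-O-methyl tetracyclic ketone
Conditions: MeOTf, 2,6-di-tert-butyl-4-methylpyridine, CH2Cl2, 0 °C
Reagents that add atoms: methyl triflate, COS(=O)(=O)C(F)(F)F
Why: O-methylation under non-basic conditions avoids enolising the ketone, so the axial C12 methyl is not epimerised.

Step 15
Reactants: 22 6-O-methyl tetracyclic ketone
Product: 23 (11R)-11-hydroxy-6-O-methyl tetracycle
Conditions: NaBH4, MeOH, −20 °C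
Reagents that add atoms: none
Why: Hydride attacks axially from the convex face, because the other face is blocked by axial C9 and the axial C12 methyl, and this gives the equatorial 11R alcohol.

Step 16
Reactants: 23 (11R)-11-hydroxy-6-O-methyl tetracycle
Product: 24 target CNP0289153.2 (1S,2S,3S,6R,7R,9S,10R,11R,12R,14S,15R)
Conditions: Ac2O, pyridine, DMAP (cat.), CH2Cl2, rt
Reagents that add atoms: acetic anhydride, CC(=O)OC(C)=O
Why: DMAP-catalysed acetylation of the only free hydroxyl proceeds with retention.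

## Compound list
1 | 6-methylhept-5-en-2-one (C10–C17) | CC(=O)CCC=C(C)C | starting material
2 | ethyl formate (C1) | CCOC=O | starting material
3 | lithium 6-methylhepta-1,5-dien-2-olate | [Li+].C=C([O-])CCC=C(C)C | intermediate
4 | (1Z)-1-hydroxy-7-methylocta-1,6-dien-3-one | O/C=C\C(=O)CCC=C(C)C | intermediate
5 | (1E)-7-methyl-3-oxoocta-1,6-dien-1-yl triflate | O=C(/C=C/OS(=O)(=O)C(F)(F)F)CCC=C(C)C | intermediate
6 | geranyl acetate (C2–C9, C18, C19) | CC(C)=CCC/C(C)=C/COC(C)=O | starting material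
7 | (2E,6E)-3,7-dimethyl-8-oxooct-2,6-dien-1-yl acetate | O=C/C(C)=C/CC/C(C)=C/COC(C)=O | intermediate
8 | (2E,6E,8S,9E)-8-hydroxy-3,7,15-trimethyl-11-oxohexadeca-2,6,9,14-tetraen-1-yl acetate | CC(C)=CCCC(=O)/C=C/[C@H](O)/C(C)=C/CC/C(C)=C/COC(C)=O | intermediate
9 | bis(chloromethylaluminium) C11-enolate/C2-alkoxide of 10 | C=C(C)[C@@H]1CCC(O[Al](C)Cl)=C[C@H]1[C@H](O[Al](C)Cl)/C(C)=C/CC/C(C)=C/COC(C)=O | intermediate
10 | cyclohexanone (1R,2S,14R) with isopropenyl at C14 | C=C(C)[C@@H]1CCC(=O)C[C@H]1[C@H](O)/C(C)=C/CC/C(C)=C/COC(C)=O | intermediate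
11 | C16-(9-BBN) borane, C2-O-(9-BBN) borinate | C[C@@H](CB2C3CCCC2CCC3)[C@@H]1CCC(=O)C[C@H]1[C@H](OB2C3CCCC2CCC3)/C(C)=C/CC/C(C)=C/COC(C)=O | intermediate
12 | 2,16-diol (1R,2S,14S,15R) | C[C@@H](CO)[C@@H]1CCC(=O)C[C@H]1[C@H](O)/C(C)=C/CC/C(C)=C/COC(C)=O | intermediate
13 | C4-mercuric trifluoroacetate of 14 | CC(=O)OC/C=C(C)/CC[C@H]([Hg]OC(=O)C(F)(F)F)[C@]2(C)OC[C@H](C)[C@@H]3CCC(=O)C[C@H]3[C@@H]2O | intermediate
14 | oxepane-fused cyclohexanone acetate (1R,2S,3S,14S,15R;7E) | CC(=O)OC/C=C(C)/CCC[C@]2(C)OC[C@H](C)[C@@H]3CCC(=O)C[C@H]3[C@@H]2O | intermediate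
15 | oxepane-fused cyclohexanone allylic alcohol | OC/C=C(C)/CCC[C@]2(C)OC[C@H](C)[C@@H]3CCC(=O)C[C@H]3[C@@H]2O | intermediate
16 | oxepane-fused keto-enal | O=C/C=C(C)/CCC[C@]2(C)OC[C@H](C)[C@@H]3CCC(=O)C[C@H]3[C@@H]2O | intermediate
17 | ten-membered aldol (1S,2S,3S,9S,10R,14S,15R;7E), 2,9-diol | C1CC[C@]2(C)OC[C@H](C)[C@@H]3CCC(=O)[C@H]([C@H]3[C@@H]2O)[C@@H](O)/C=C1\C | intermediate
18 | tetracyclic ketone (1S,2S,3S,9S,10R,14S,15R;7E) | C1CC[C@]2(C)OC[C@H](C)[C@@H]3CCC(=O)[C@@H]4[C@H]3[C@@H]2O[C@H]4/C=C1\C | intermediate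
19 | (6R)-6-hydroxy tetracyclic ketone | O[C@@H]1CC[C@]2(C)OC[C@H](C)[C@@H]3CCC(=O)[C@@H]4[C@H]3[C@@H]2O[C@H]4/C=C1\C | intermediate
20 | 12-methylene-6-hydroxy tetracyclic ketone | O[C@@H]1CC[C@]2(C)OC[C@H](C)[C@@H]3CC(=C)C(=O)[C@@H]4[C@H]3[C@@H]2O[C@H]4/C=C1\C | intermediate
21 | (6R,7R,12R) saturated hydroxy ketone | O[C@@H]1CC[C@]2(C)OC[C@H](C)[C@@H]3C[C@@H](C)C(=O)[C@@H]4[C@H]3[C@@H]2O[C@H]4C[C@H]1C | intermediate
22 | 6-O-methyl tetracyclic ketone | CO[C@@H]1CC[C@]2(C)OC[C@H](C)[C@@H]3C[C@@H](C)C(=O)[C@@H]4[C@H]3[C@@H]2O[C@H]4C[C@H]1C | intermediate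
23 | (11R)-alcohol | CO[C@@H]1CC[C@]2(C)OC[C@H](C)[C@@H]3C[C@@H](C)[C@@H](O)[C@@H]4[C@H]3[C@@H]2O[C@H]4C[C@H]1C | intermediate
24 | CNP0289153.2 | CO[C@@H]1CC[C@]2(C)OC[C@H](C)[C@@H]3C[C@@H](C)[C@@H](OC(C)=O)[C@@H]4[C@H]3[C@@H]2O[C@H]4C[C@H]1C | target

## Step count and risks
Total steps: 16. Longest linear sequence: 15 (steps 1, 2, 4–16).

**Step 4** may fail in the enantioselectivity or the reactivity of the β-acyl vinyl triflate. The fallback sets out from 5 and 7 and comes back at 8.
- The coupling is run without a ligand and gives the racemic alcohol rac-8 F1.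
- F1 is then resolved by Sharpless kinetic resolution with Ti(Oi-Pr)4, D-(−)-DIPT and 0.6 equiv t-BuOOH.
- The (R)-enantiomer is epoxidised at Δ3 to the erythro epoxy alcohol F2, which is separated, and (S)-8 is recovered.

**Step 5** may fail because hydride shifts or ionisation compete with ene termination. The fallback sets out from 1 and comes back at 10. It replaces the plain alkene by an allylsilane, so that the cation is terminated by loss of silicon.
- Ozonolysis of 1 gives 4-oxopentanal F3.
- A Seyferth–Fleming Wittig reaction gives 6-methyl-7-(trimethylsilyl)hept-5-en-2-one F4. The ylide is made from ethyltriphenylphosphonium bromide, n-BuLi, ICH2SiMe3 and n-BuLi.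
- The operations of steps 1, 2 and 4 then give the hydroxymethylene ketone F5, the enol triflate F6 and the allylsilane analogue of 8 F7.
- TiCl4 at −78 °C closes C14–C1 in an intramolecular Hosomi–Sakurai reaction and gives 10.

**Step 10** may fail because the ten-membered closure is too slow. The fallback sets out from 15 and comes back at 18. It makes the C–O bond first and the C–C bond by C–H oxidation.
- Methyl chloroformate and pyridine give the allylic methyl carbonate F8.
- Pd2(dba)3/dppf closes the nine-membered allyl ether F9 by Tsuji–Trost O-allylation of 2-OH.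
- Isopropenyl acetate and TsOH give the Δ10 enol acetate F10, which equilibrates with its regioisomer.
- DDQ, LiClO4 and 2,6-dichloropyridine oxidise the allylic ether C9–H to the oxocarbenium ion. The enol acetate carbon C10 captures this ion and gives 18.

Further compounds
F1 | step 4 | rac-8 | CC(C)=CCCC(=O)/C=C/C(O)/C(C)=C/CC/C(C)=C/COC(C)=O
F2 | step 4 | (2R)-3,4-epoxy alcohol from ent-8 (erythro) | CC(C)=CCCC(=O)/C=C/[C@@H](O)[C@@]1(C)O[C@@H]1CC/C(C)=C/COC(C)=O
F3 | step 5 | 4-oxopentanal | CC(=O)CCC=O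
F4 | step 5 | 6-methyl-7-(trimethylsilyl)hept-5-en-2-one | CC(=O)CCC=C(C)C[Si](C)(C)C
F5 | step 5 | (1Z)-1-hydroxy-7-methyl-8-(trimethylsilyl)octa-1,6-dien-3-one | O/C=C\C(=O)CCC=C(C)C[Si](C)(C)C
F6 | step 5 | (1E)-7-methyl-3-oxo-8-(trimethylsilyl)octa-1,6-dien-1-yl triflate | O=C(/C=C/OS(=O)(=O)C(F)(F)F)CCC=C(C)C[Si](C)(C)C
F7 | step 5 | 16-trimethylsilyl analogue of 8 (2S) | C[Si](C)(C)CC(C)=CCCC(=O)/C=C/[C@H](O)/C(C)=C/CC/C(C)=C/COC(C)=O
F8 | step 10 | C9 methyl carbonate of 15 | COC(=O)OC/C=C(C)/CCC[C@]2(C)OC[C@H](C)[C@@H]3CCC(=O)C[C@H]3[C@@H]2O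
F9 | step 10 | nine-membered C2–O–C9H2 allyl ether ketone | C1CC[C@]2(C)OC[C@H](C)[C@@H]3CCC(=O)C[C@H]3[C@@H]2OC/C=C1\C
F10 | step 10 | Δ10 enol acetate of F9 | C1CC[C@]2(C)OC[C@H](C)[C@@H]3CCC(OC(C)=O)=C[C@H]3[C@@H]2OC/C=C1\C
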